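## The problem

Target 23 is a benzofuran neolignan. Its core is a 2,3-dihydrobenzofuran whose ring A carries a methoxy group at C7 and, at C5, a three-carbon chain ending in an (E)-ferulate ester. C2 carries a 4-hydroxy-3-methoxyphenyl group (ring C) and C3 a hydroxymethyl group.

The only stereocentres are the adjacent C2 (R) and C3 (S), trans across the five-membered ring. Either can direct the other during ring formation, but nothing else in the molecule can, so the absolute configuration must come from a reagent, a catalyst or a resolution.

There are two primary oxygen atoms, one free (on C3) and one acylated (the propanol), so the ester has to be placed without a selective acylation of a diol.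

C2 is a benzylic ether carbon para to a phenol. Acid, or base acting on the free phenol, can open the O1–C2 bond through a para-quinone methide and scramble C2, so the ring C phenol should stay masked until the end and the end-game must be close to neutral. The conjugated ester and its styrenic double bond exclude hydrogenolysis, hydride reagents and hot hydroxide late in the route, which points to silyl ethers as the only protecting groups.

The enabling feature is that C2 is a single carbon bonded to O1, C3 and ring C, while the other four ring atoms, O1–C7a–C3a–C3, are exactly the heterodiene of an ortho-quinone methide of ring A. Ring A has only one ortho position free for such a quinone methide, and its para position (C5) can hold a bromine atom that later anchors the side chain.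

## Retrosynthesis

**23 from 22.** No skeletal bond is cut. 23 is traced to its tris-silyl ether 22, with a tert-butyldiphenylsilyl group on the C3 hydroxymethyl oxygen and triisopropylsilyl groups on both phenols. Benzyl ethers are excluded because hydrogenolysis would reduce the cinnamate double bond and could cleave the benzylic O1–C2 bond; acetals are excluded because their removal by acid would ionise C2. 22 is no simpler, but one buffered fluoride treatment then ends the synthesis. The forward step only has to keep the medium from becoming basic.

**22 from 17 and 20.** The C5–CH2 bond between ring A and the propyl chain is cut, giving aryl bromide 17 and allyl ester 20, which is joined through its 9-BBN adduct 21. The neighbouring cut, the ester C–O bond, would need a 3-arylpropanol to be acylated in the presence of, or after separate protection of, the C3 hydroxymethyl group. The sp2–sp3 coupling brings the chain in with the ester already made. 17 holds the whole stereodefined core and 20 is two steps from ferulic acid 18. The forward reaction must hydroborate the allyl double bond in preference to the cinnamate, and must couple an electron-rich aryl bromide without harming an ester or aryl silyl ethers.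

**17 from 5 and 13.** Both bonds to C2 that lie in the ring, C2–C3 and O1–C2, are cut. C2 is removed as the benzylic carbon of sulfonium salt 13 (reacting as ylide 15), and the rest is ortho-quinone methide 14, stored as its toluenesulfinate adduct 5. Cutting only O1–C2 or only C2–C3 would leave an open-chain precursor that still contains a stereocentre to be made separately. This cut makes the ring and both stereocentres in one operation from two fragments of a few steps each. Chirality is needed only in the sulfide 8, which is released again. The forward reaction must add the ylide carbon to the exocyclic carbon of 14, close betaine 16 with inversion, and transmit the configuration of the sulfide to C2 and from there to C3.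

**5 from 1.** The C–S bond of 5 is cut to the benzylic alcohol 4, the O–Si bond of 4 to triol 3, and the bond between the benzylic carbon and the CH2O carbon of 3 to aldehyde 1 and a hydroxymethyl anion equivalent. 5-Bromo-o-vanillin 1 already carries every ring A substituent, including the bromine, in the right places. A silylmethyl Grignard reagent followed by C–Si oxidation (through 2) is preferred to an alkoxymethyllithium because it tolerates the aryl bromide and leaves an oxygen that can be silylated as wished. The silyl group is tert-butyldiphenylsilyl because it must survive the sulfinic acid used to make 5.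

**13 from 12 and 8.** The S–CH2 bond is cut to benzylic bromide 12 and (2R,5R)-2,5-dimethylthiolane 8. Bromide 12 comes from vanillin 9 by silylation (10), reduction (11) and bromination. Sulfide 8 comes from (2S,5S)-hexane-2,5-diol 6 through bis-mesylate 7 by double displacement with sulfide. The C2 axis of 8 makes the two sulfur lone pairs equivalent, so alkylation gives 13 as one stereoisomer.

**20 from 18.** The ester C–O bond and the phenolic O–Si bond are cut: ferulic acid 18 is allylated on the carboxylate (19) and silylated on the phenol (20). The (E)-alkene is bought with 18 and never touched.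

## Roads not taken

**Alternative 1: aryl radical cyclisation with aminoxyl trapping.** The cut is C3–C3a, with the CH2–O bond made in the same step. An aryl radical generated from the C–I bond of allyl aryl ether A1 by photoexcited fac-Ir(ppy)3 cyclises 5-exo onto the vinyl group, and TEMPO traps the primary radical to give A2.
- Merits: C2 is a stereocentre already present in A1 and steers C3 into the trans relationship in a well-behaved radical ring closure. The conditions are neutral.
- Weak points: A1 has to be made as a single enantiomer by O-alkylation of a 2,6-disubstituted phenol at a carbon that is both benzylic and allylic and para to a silyloxy group. Ionisation, SN2' attack and loss of optical purity all threaten there. The aryl radical can also abstract the activated C2–H through a 1,5-shift. After the ring closure, the N–O bond and the benzyl ether of A2 must be cleaved in an order that lets the ferulate be attached to only one of two primary alcohols, which adds about four steps.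
- Comparison: in ring formation this road is at least as secure as the chosen one, because the stereochemical information is in the substrate. The chosen plan sets against it a shorter route to both partners (5 in three steps, 13 in four), no redox adjustment at C3 afterwards, and an ester that arrives complete.

**Alternative 2: dirhodium carbenoid C–H insertion.** The cut is C2–C3. Aryldiazoacetate A3 loses nitrogen at Rh2(DOSP)4 (the enantiomer that gives 2R) and the carbenoid carbon inserts into a C–H bond of the benzylic ether CH2 to give ester A4.
- Merits: both stereocentres arise from an achiral precursor with a catalytic source of chirality, and the reaction class is established for 2-aryl-2,3-dihydrobenzofuran-3-carboxylates. In these two respects it is better than the chosen plan, which uses a stoichiometric, though recoverable, chiral sulfide whose sense of induction in this annulation still has to be confirmed.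
- Weak points: insertion into a methylene group tends to give the cis ester kinetically, so a base epimerisation at C3 is usually needed. The diazo group demands a one-carbon homologation of the aldehyde carbon of 1 before diazo transfer. The ester of A4 must then be reduced and the alcohol protected. The carbenoid also has the electron-rich ring C within reach.
- Comparison: the chosen plan answers with precursors that are shorter to make and a C3 substituent delivered at the right oxidation level. This road is kept as the fallback for the key step.

**Alternative 3: oxidative para-quinone methide oxa-cyclisation.** The cut is O1–C2 only. Ag2O oxidises the 4-hydroxy-3-methoxybenzyl unit of phenol A5 to a para-quinone methide, and the ring A phenol adds to its exocyclic carbon to give A6.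
- Merits: the closure is biomimetic and mild, and gives the trans ring because the C3 substituent directs the addition. The ring closure itself is probably more reliable than the annulation of the chosen plan.
- Weak points: it makes one bond and one stereocentre. C3 of A5 and the C2–C3 bond must already be in place, so the absolute configuration has to come from an earlier, separate asymmetric C–C bond formation. The oxidant must choose the ring C phenol over the ring A phenol, and the para-quinone methide can also lose the C3 proton to give a stilbene.
- Comparison: the chosen plan sets against the safer closure the fact that ring, C2–C3 bond and both stereocentres come in one step, and that it needs no auxiliary chemistry before the ring is formed.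

Key step: step 10

Assumption: ylide 15 is taken to react through the same face as in benzylidene transfer from sulfide 8 to aldehydes, which gives (R) at C2 after the invertive closure. If the annulation shows the opposite sense, the mirror-image sulfide from (2R,5R)-hexane-2,5-diol is used and nothing else changes.

## Route

Step 1
Reactants: 1 5-bromo-2-hydroxy-3-methoxybenzaldehyde (5-bromo-o-vanillin)
Product: 3 rac-1-(5-bromo-2-hydroxy-3-methoxyphenyl)ethane-1,2-diol, via beta-hydroxysilane 2 (not isolated)
Conditions: (i-PrO)Me2SiCH2MgCl (3 equiv, from (i-PrO)Me2SiCH2Cl and Mg), THF, 0 °C to rt; then 30% H2O2, KF, KHCO3, THF/MeOH, rt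
Reagents that add atoms: (isopropoxydimethylsilyl)methylmagnesium chloride, CC(C)O[Si](C)(C)C[Mg]Cl; hydrogen peroxide, OO
Why: Grignard addition to the aldehyde (the first equivalent is spent on the phenol) followed by Tamao–Kumada oxidation of the C–Si bond is a standard nucleophilic hydroxymethylation; the aryl bromide is inert to the Grignard reagent at this temperature, and the new centre is racemic, which does not matter because it is erased in step 10.

Step 2
Reactants: 3 rac-1-(5-bromo-2-hydroxy-3-methoxyphenyl)ethane-1,2-diol
Product: 4 rac-4-bromo-2-[2-(tert-butyldiphenylsilyloxy)-1-hydroxyethyl]-6-methoxyphenol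
Conditions: TBDPSCl (1.05 equiv), imidazole, DMF, 0 °C
Reagents that add atoms: tert-butyl(chloro)diphenylsilane, CC(C)(C)[Si](Cl)(c1ccccc1)c1ccccc1
Why: Selective silylation of the primary hydroxyl; the bulky chlorosilane discriminates against the secondary benzylic alcohol and against the phenol, which is flanked by two ortho substituents and hydrogen-bonded, and an alkyl silyl ether is favoured over an aryl silyl ether in any case.

Step 3
Reactants: 4 rac-4-bromo-2-[2-(tert-butyldiphenylsilyloxy)-1-hydroxyethyl]-6-methoxyphenol
Product: 5 rac-4-bromo-2-[2-(tert-butyldiphenylsilyloxy)-1-(4-methylbenzenesulfonyl)ethyl]-6-methoxyphenol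
Conditions: p-TolSO2H (2 equiv), CH2Cl2, 4 Å MS, rt
Reagents that add atoms: 4-methylbenzenesulfinic acid, Cc1ccc(S(=O)O)cc1
Why: Acid-promoted substitution of an ortho-hydroxybenzylic alcohol through its quinone methide or benzylic cation, with the sulfinate attacking through sulfur to give the sulfone; this is the usual preparation of 2-(1-sulfonylalkyl)phenols, and the medium is mild and non-nucleophilic enough for the tert-butyldiphenylsilyl ether.

Step 4
Reactants: 6 (2S,5S)-hexane-2,5-diol
Product: 7 (2S,5S)-hexane-2,5-diyl dimethanesulfonate
Conditions: MsCl, Et3N, CH2Cl2, 0 °C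
Reagents that add atoms: methanesulfonyl chloride, CS(=O)(=O)Cl
Why: Mesylation at oxygen leaves both stereocentres untouched.

Step 5
Reactants: 7 (2S,5S)-hexane-2,5-diyl dimethanesulfonate
Product: 8 (2R,5R)-2,5-dimethylthiolane
Conditions: Na2S·9H2O, DMSO, rt
Reagents that add atoms: sodium sulfide, [Na+].[Na+].[S-2]
Why: Two successive SN2 displacements by sulfide, the second a 5-exo-tet ring closure, invert both centres and give the C2-symmetric trans thiolane.

Step 6
Reactants: 9 vanillin (4-hydroxy-3-methoxybenzaldehyde)
Product: 10 3-methoxy-4-(triisopropylsilyloxy)benzaldehyde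
Conditions: TIPSCl, imidazole, DMF, rt
Reagents that add atoms: chlorotri(propan-2-yl)silane, CC(C)[Si](Cl)(C(C)C)C(C)C
Why: Routine silylation of a phenol; the triisopropylsilyl ether is chosen because it withstands carbonate and aqueous phosphate in steps 10 and 13.

Step 7
Reactants: 10 3-methoxy-4-(triisopropylsilyloxy)benzaldehyde
Product: 11 [3-methoxy-4-(triisopropylsilyloxy)phenyl]methanol
Conditions: NaBH4, MeOH, 0 °C
Reagents that add atoms: none
Why: Borohydride reduction of an aromatic aldehyde; the aryl silyl ether is stable at this temperature.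

Step 8
Reactants: 11 [3-methoxy-4-(triisopropylsilyloxy)phenyl]methanol
Product: 12 4-(bromomethyl)-2-methoxy-1-(triisopropylsilyloxy)benzene
Conditions: PBr3 (0.4 equiv), Et2O, 0 °C; used at once without chromatography
Reagents that add atoms: phosphorus tribromide, BrP(Br)Br
Why: Bromination of a benzylic alcohol through its phosphite ester; the electron-rich bromide is reactive and is therefore taken on crude.

Step 9
Reactants: 12 4-(bromomethyl)-2-methoxy-1-(triisopropylsilyloxy)benzene; 8 (2R,5R)-2,5-dimethylthiolane
Product: 13 (2R,5R)-1-[3-methoxy-4-(triisopropylsilyloxy)benzyl]-2,5-dimethylthiolan-1-ium tetrafluoroborate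
Conditions: 8 (1.3 equiv), NaBF4 (sat. aq.), CH2Cl2, rt
Reagents that add atoms: sodium tetrafluoroborate, [Na+].F[B-](F)(F)F
Why: S-Alkylation of a dialkyl sulfide by a benzylic bromide; exchange of bromide for the non-nucleophilic tetrafluoroborate stops the reverse dealkylation, and the C2 axis of 8 makes both lone pairs equivalent so that one sulfonium stereoisomer forms.

Step 10
Reactants: 5 rac-4-bromo-2-[2-(tert-butyldiphenylsilyloxy)-1-(4-methylbenzenesulfonyl)ethyl]-6-methoxyphenol; 13 (2R,5R)-1-[3-methoxy-4-(triisopropylsilyloxy)benzyl]-2,5-dimethylthiolan-1-ium tetrafluoroborate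
Product: 17 (2R,3S)-5-bromo-3-[(tert-butyldiphenylsilyloxy)methyl]-7-methoxy-2-[3-methoxy-4-(triisopropylsilyloxy)phenyl]-2,3-dihydro-1-benzofuran, via ortho-quinone methide 14 (not isolated), via sulfonium ylide 15 (not isolated), via phenoxide sulfonium betaine 16 (not isolated)
Conditions: 13 (1.5 equiv), Cs2CO3 (3.5 equiv), MeCN/CH2Cl2, −20 to 0 °C, slow addition of 5
Reagents that add atoms: none
Why: Cs2CO3 deprotonates phenol 5, whose phenoxide expels toluenesulfinate in a 1,4-elimination to give quinone methide 14, and the same base reversibly deprotonates salt 13 at the benzylic carbon to ylide 15. The ylide carbon adds to the exocyclic carbon of 14 (bond C2–C3), ring A rearomatises to betaine 16, and the phenoxide displaces the thiolane from C2 in a 5-exo-tet SN2 closure (bond O1–C2) that releases sulfide 8 for recovery. The closest known reaction type is the carbonate-mediated [4+1] annulation of sulfonium ylides with ortho-quinone methides released from 2-(1-tosylalkyl)phenols, a homologue of the Corey–Chaykovsky reaction that is established for carbonyl-stabilised ylides and is applied here to a semi-stabilised benzylic ylide on a chiral sulfide. C2 is controlled by the C2-symmetric thiolane: 13 is a single stereoisomer, the flanking methyl groups fix the ylide conformation and shield one face, and the invertive closure turns the face selectivity of the C–C bond formation into (R) at C2. C3 is controlled relative to C2 in the addition step, where the aryl group of the ylide and the silyloxymethyl arm of the E-configured quinone methide should avoid each other, so that closure gives the trans ring. The step needs carbon attack of the ylide on 14 to beat both O-benzylation of the phenoxide by 13 and the [1,5]-hydrogen shift of 14 to a silyl enol ether; slow addition of 5 to an excess of ylide at low temperature is meant to secure this. Regiochemistry is not at issue, because ring A has one benzylic leaving group ortho to the phenol and bromine in the para position.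

Step 11
Reactants: 18 ferulic acid ((E)-3-(4-hydroxy-3-methoxyphenyl)prop-2-enoic acid)
Product: 19 prop-2-en-1-yl (E)-3-(4-hydroxy-3-methoxyphenyl)prop-2-enoate
Conditions: allyl bromide (1.1 equiv), KHCO3, DMF, rt
Reagents that add atoms: allyl bromide, C=CCBr
Why: O-Alkylation of the carboxylate; hydrogen carbonate deprotonates the acid but not the phenol, so only the ester forms.

Step 12
Reactants: 19 prop-2-en-1-yl (E)-3-(4-hydroxy-3-methoxyphenyl)prop-2-enoate
Product: 20 prop-2-en-1-yl (E)-3-[3-methoxy-4-(triisopropylsilyloxy)phenyl]prop-2-enoate
Conditions: TIPSCl, imidazole, DMF, rt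
Reagents that add atoms: chlorotri(propan-2-yl)silane, CC(C)[Si](Cl)(C(C)C)C(C)C
Why: Routine silylation of the phenol, which would otherwise consume borane in step 13.

Step 13
Reactants: 20 prop-2-en-1-yl (E)-3-[3-methoxy-4-(triisopropylsilyloxy)phenyl]prop-2-enoate; 17 (2R,3S)-5-bromo-3-[(tert-butyldiphenylsilyloxy)methyl]-7-methoxy-2-[3-methoxy-4-(triisopropylsilyloxy)phenyl]-2,3-dihydro-1-benzofuran
Product: 22 3-{(2R,3S)-3-[(tert-butyldiphenylsilyloxy)methyl]-7-methoxy-2-[3-methoxy-4-(triisopropylsilyloxy)phenyl]-2,3-dihydro-1-benzofuran-5-yl}propyl (E)-3-[3-methoxy-4-(triisopropylsilyloxy)phenyl]prop-2-enoate, via B-alkyl-9-BBN adduct 21 (not isolated)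
Conditions: 20 (1.3 equiv), 9-BBN (1.35 equiv), THF, 0 °C to rt; then 17, PdCl2(dppf)·CH2Cl2 (5 mol %), K3PO4 (3 M aq.), DMF/THF, 50 °C
Reagents that add atoms: none
Why: 9-BBN hydroborates the terminal allyl double bond anti-Markovnikov and should leave the electron-poor conjugated cinnamate alkene and the ester alone; the B-alkyl Suzuki–Miyaura coupling then joins the primary alkyl group to C5 under mild aqueous phosphate, which does not touch the ring stereocentres. The ferrocenyl bisphosphine on palladium favours reductive elimination over beta-hydride elimination of the alkyl group.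

Step 14
Reactants: 22 3-{(2R,3S)-3-[(tert-butyldiphenylsilyloxy)methyl]-7-methoxy-2-[3-methoxy-4-(triisopropylsilyloxy)phenyl]-2,3-dihydro-1-benzofuran-5-yl}propyl (E)-3-[3-methoxy-4-(triisopropylsilyloxy)phenyl]prop-2-enoate
Product: 23 3-[(2R,3S)-2-(4-hydroxy-3-methoxyphenyl)-3-(hydroxymethyl)-7-methoxy-2,3-dihydro-1-benzofuran-5-yl]propyl (E)-3-(4-hydroxy-3-methoxyphenyl)prop-2-enoate (CNP0149450.1)
Conditions: TBAF (5 equiv), AcOH (5 equiv), THF, 0 °C to rt
Reagents that add atoms: none
Why: Fluoride cleavage of the two aryl silyl ethers and the primary alkyl silyl ether; buffering with acetic acid keeps the freed ring C phenol protonated, so the O1–C2 bond is not opened through a para-quinone methide and the ester is not attacked.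

## Compound list

1 | 5-bromo-2-hydroxy-3-methoxybenzaldehyde (5-bromo-o-vanillin) | O=Cc1cc(Br)cc(OC)c1O | starting material
2 | rac-4-bromo-2-{1-hydroxy-2-[dimethyl(propan-2-yloxy)silyl]ethyl}-6-methoxyphenol (present as its magnesium salt) | COc1cc(Br)cc(C(O)C[Si](C)(C)OC(C)C)c1O | intermediate
3 | rac-1-(5-bromo-2-hydroxy-3-methoxyphenyl)ethane-1,2-diol | COc1cc(Br)cc(C(O)CO)c1O | intermediate
4 | rac-4-bromo-2-[2-(tert-butyldiphenylsilyloxy)-1-hydroxyethyl]-6-methoxyphenol | COc1cc(Br)cc(C(O)CO[Si](c2ccccc2)(c2ccccc2)C(C)(C)C)c1O | intermediate
5 | rac-4-bromo-2-[2-(tert-butyldiphenylsilyloxy)-1-(4-methylbenzenesulfonyl)ethyl]-6-methoxyphenol | COc1cc(Br)cc(C(CO[Si](c2ccccc2)(c2ccccc2)C(C)(C)C)S(=O)(=O)c2ccc(C)cc2)c1O | intermediate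
6 | (2S,5S)-hexane-2,5-diol | C[C@H](O)CC[C@H](C)O | starting material
7 | (2S,5S)-hexane-2,5-diyl dimethanesulfonate | C[C@H](OS(C)(=O)=O)CC[C@H](C)OS(C)(=O)=O | intermediate
8 | (2R,5R)-2,5-dimethylthiolane | C[C@@H]1CC[C@@H](C)S1 | intermediate
9 | vanillin (4-hydroxy-3-methoxybenzaldehyde) | O=Cc1ccc(O)c(OC)c1 | starting material
10 | 3-methoxy-4-(triisopropylsilyloxy)benzaldehyde | O=Cc1ccc(O[Si](C(C)C)(C(C)C)C(C)C)c(OC)c1 | intermediate
11 | [3-methoxy-4-(triisopropylsilyloxy)phenyl]methanol | OCc1ccc(O[Si](C(C)C)(C(C)C)C(C)C)c(OC)c1 | intermediate
12 | 4-(bromomethyl)-2-methoxy-1-(triisopropylsilyloxy)benzene | BrCc1ccc(O[Si](C(C)C)(C(C)C)C(C)C)c(OC)c1 | intermediate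
13 | (2R,5R)-1-[3-methoxy-4-(triisopropylsilyloxy)benzyl]-2,5-dimethylthiolan-1-ium tetrafluoroborate | C[C@@H]1CC[C@@H](C)[S+]1Cc1ccc(O[Si](C(C)C)(C(C)C)C(C)C)c(OC)c1.F[B-](F)(F)F | intermediate
14 | (E)-4-bromo-6-[2-(tert-butyldiphenylsilyloxy)ethylidene]-2-methoxycyclohexa-2,4-dien-1-one (ortho-quinone methide, silyloxymethyl group anti to the carbonyl) | O=C1C(OC)=CC(Br)=C/C1=C\CO[Si](c2ccccc2)(c3ccccc3)C(C)(C)C | intermediate
15 | (2R,5R)-2,5-dimethylthiolan-1-ium-1-yl [3-methoxy-4-(triisopropylsilyloxy)phenyl]methanide (sulfonium ylide) | C[C@@H]1CC[C@@H](C)[S+]1[CH-]c1ccc(O[Si](C(C)C)(C(C)C)C(C)C)c(OC)c1 | intermediate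
16 | 4-bromo-2-{(1S,2S)-3-(tert-butyldiphenylsilyloxy)-1-[(2R,5R)-2,5-dimethylthiolan-1-ium-1-yl]-1-[3-methoxy-4-(triisopropylsilyloxy)phenyl]propan-2-yl}-6-methoxyphenolate (betaine) | [O-]c1c(OC)cc(Br)cc1[C@@H](CO[Si](c2ccccc2)(c3ccccc3)C(C)(C)C)[C@@H](c4ccc(O[Si](C(C)C)(C(C)C)C(C)C)c(OC)c4)[S+]5[C@H](C)CC[C@H]5C | intermediate
17 | (2R,3S)-5-bromo-3-[(tert-butyldiphenylsilyloxy)methyl]-7-methoxy-2-[3-methoxy-4-(triisopropylsilyloxy)phenyl]-2,3-dihydro-1-benzofuran | Brc1cc(OC)c2c(c1)[C@@H](CO[Si](c3ccccc3)(c3ccccc3)C(C)(C)C)[C@H](c3ccc(O[Si](C(C)C)(C(C)C)C(C)C)c(OC)c3)O2 | intermediate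
18 | ferulic acid ((E)-3-(4-hydroxy-3-methoxyphenyl)prop-2-enoic acid) | COc1cc(/C=C/C(=O)O)ccc1O | starting material
19 | prop-2-en-1-yl (E)-3-(4-hydroxy-3-methoxyphenyl)prop-2-enoate | C=CCOC(=O)/C=C/c1ccc(O)c(OC)c1 | intermediate
20 | prop-2-en-1-yl (E)-3-[3-methoxy-4-(triisopropylsilyloxy)phenyl]prop-2-enoate | C=CCOC(=O)/C=C/c1ccc(O[Si](C(C)C)(C(C)C)C(C)C)c(OC)c1 | intermediate
21 | 3-(9-borabicyclo[3.3.1]nonan-9-yl)propyl (E)-3-[3-methoxy-4-(triisopropylsilyloxy)phenyl]prop-2-enoate | O=C(/C=C/c1ccc(O[Si](C(C)C)(C(C)C)C(C)C)c(OC)c1)OCCCB1C2CCCC1CCC2 | intermediate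
22 | 3-{(2R,3S)-3-[(tert-butyldiphenylsilyloxy)methyl]-7-methoxy-2-[3-methoxy-4-(triisopropylsilyloxy)phenyl]-2,3-dihydro-1-benzofuran-5-yl}propyl (E)-3-[3-methoxy-4-(triisopropylsilyloxy)phenyl]prop-2-enoate | COc1cc(/C=C/C(=O)OCCCc2cc(OC)c3c(c2)[C@@H](CO[Si](c2ccccc2)(c2ccccc2)C(C)(C)C)[C@H](c2ccc(O[Si](C(C)C)(C(C)C)C(C)C)c(OC)c2)O3)ccc1O[Si](C(C)C)(C(C)C)C(C)C | intermediate
23 | 3-[(2R,3S)-2-(4-hydroxy-3-methoxyphenyl)-3-(hydroxymethyl)-7-methoxy-2,3-dihydro-1-benzofuran-5-yl]propyl (E)-3-(4-hydroxy-3-methoxyphenyl)prop-2-enoate | COc1cc(/C=C/C(=O)OCCCc2cc(OC)c3c(c2)[C@@H](CO)[C@H](c2ccc(O)c(OC)c2)O3)ccc1O | target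

## Step count and least certain steps

Total: 14 steps. Longest linear sequence: 7 steps (9 → 10 → 11 → 12 → 13 → 17 → 22 → 23; steps 6, 7, 8, 9, 10, 13, 14).

**Step 10 (key step).** Three processes can spoil it.
- The electron-rich benzylic sulfonium salt can act as an alkylating agent, so O-benzylation of the ring A phenoxide (or ionisation of the salt) may compete with ylide formation.
- The quinone methide can isomerise by [1,5]-hydrogen shift to a silyl enol ether before it is captured.
- Face selectivity may be incomplete, either at the ylide (loss of enantiomeric purity) or at the quinone methide (formation of the cis ring). A cis product cannot be corrected by epimerisation at C2, since that would give the enantiomeric trans series.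

The fallback gives up the annulation for an enantioselective carbenoid C–H insertion. It sets out from bromide 12 and commercial 4-bromo-2-methoxyphenol and comes back at 17.
- Iodination of the phenol ortho to the hydroxyl group (NIS, cat. TsOH, MeCN) would give 4-bromo-2-iodo-6-methoxyphenol F1.
- Williamson alkylation with 12 (K2CO3, DMF) would give the benzyl aryl ether F2.
- Coupling of the C–I bond with ethyl diazoacetate (Pd(PPh3)4, Ag2CO3, Et3N, toluene, rt) would give the aryldiazoacetate F3.
- A chiral dirhodium tetracarboxylate such as Rh2(S-PTTL)4, or its mirror image if the sense requires it, in toluene at low temperature should insert the carbenoid into the benzylic ether C–H bond to give the cis ester F4.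
- DBU in toluene would epimerise F4 at C3 to the trans ester F5.
- DIBAL-H reduction to the primary alcohol F6 and silylation with TBDPSCl and imidazole would return 17.

**Step 3.** Ionisation of the benzylic alcohol is slowed by the neighbouring oxygen. The cation can instead undergo a 1,2-hydride shift to an arylacetaldehyde, and the water set free together with the sulfinic acid may erode the silyl ether. The fallback changes the order so that no silyl ether sees acid; it sets out from triol 3 and comes back at 5. Exchange with TolSO2Na in aqueous HCO2H would give the sulfonyl diol F7, whose primary hydroxyl is then silylated with TBDPSCl, AgNO3 and pyridine in THF at 0 °C. That medium is too weakly basic to release the quinone methide.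

**Step 13.** 9-BBN may reduce or hydroborate the cinnamate in competition with the allyl group. Oxidative addition to the electron-rich bromide may be slow enough for protodeboronation or ester hydrolysis to take over. The fallback couples a simpler borane and makes the ester afterwards; it sets out from 17 and 20 and comes back at 22.
- Hydroboration of commercial allyloxy-tert-butyldimethylsilane with 9-BBN would give the alkylborane F8.
- Coupling with 17 under the same catalyst would give the arylpropyl silyl ether F9.
- PPTS in EtOH would remove only the primary tert-butyldimethylsilyl group to give the arylpropanol F10.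
- Ester 20 would be deallylated with Pd(PPh3)4 and morpholine to 4-O-triisopropylsilylferulic acid F11.
- Steglich esterification of F10 with F11 (EDC·HCl, DMAP, CH2Cl2) would give 22. The C3 oxygen stays silylated throughout, so no diol has to be differentiated.

**Step 9.** The bromide 12 may hydrolyse or oligomerise in the two-phase medium before the sulfide captures it, and alkylation is reversible as long as bromide is the counter-ion. The fallback avoids the bromide altogether; it sets out from alcohol 11 and sulfide 8 and comes back at 13. Dehydrative S-alkylation with HBF4·OEt2 in Et2O at 0 °C would generate the benzylic cation in the presence of the sulfide and give the tetrafluoroborate directly. No new compound is involved.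

## Further compounds

F1 | step 10 | 4-bromo-2-iodo-6-methoxyphenol | COc1cc(Br)cc(I)c1O
F2 | step 10 | 5-bromo-1-iodo-3-methoxy-2-{[3-methoxy-4-(triisopropylsilyloxy)phenyl]methoxy}benzene | COc1cc(Br)cc(I)c1OCc1ccc(O[Si](C(C)C)(C(C)C)C(C)C)c(OC)c1
F3 | step 10 | ethyl 2-(5-bromo-3-methoxy-2-{[3-methoxy-4-(triisopropylsilyloxy)phenyl]methoxy}phenyl)-2-diazoacetate | CCOC(=O)C(=[N+]=[N-])c1cc(Br)cc(OC)c1OCc1ccc(O[Si](C(C)C)(C(C)C)C(C)C)c(OC)c1
F4 | step 10 | ethyl (2R,3S)-5-bromo-7-methoxy-2-[3-methoxy-4-(triisopropylsilyloxy)phenyl]-2,3-dihydro-1-benzofuran-3-carboxylate (cis) | Brc1cc(OC)c2c(c1)[C@H](C(=O)OCC)[C@H](c1ccc(O[Si](C(C)C)(C(C)C)C(C)C)c(OC)c1)O2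
F5 | step 10 | ethyl (2R,3R)-5-bromo-7-methoxy-2-[3-methoxy-4-(triisopropylsilyloxy)phenyl]-2,3-dihydro-1-benzofuran-3-carboxylate (trans) | Brc1cc(OC)c2c(c1)[C@@H](C(=O)OCC)[C@H](c1ccc(O[Si](C(C)C)(C(C)C)C(C)C)c(OC)c1)O2
F6 | step 10 | {(2R,3S)-5-bromo-7-methoxy-2-[3-methoxy-4-(triisopropylsilyloxy)phenyl]-2,3-dihydro-1-benzofuran-3-yl}methanol | Brc1cc(OC)c2c(c1)[C@@H](CO)[C@H](c1ccc(O[Si](C(C)C)(C(C)C)C(C)C)c(OC)c1)O2
F7 | step 3 | rac-4-bromo-2-[2-hydroxy-1-(4-methylbenzenesulfonyl)ethyl]-6-methoxyphenol | COc1cc(Br)cc(C(CO)S(=O)(=O)c2ccc(C)cc2)c1O
F8 | step 13 | 9-[3-(tert-butyldimethylsilyloxy)propyl]-9-borabicyclo[3.3.1]nonane | CC(C)(C)[Si](C)(C)OCCCB1C2CCCC1CCC2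
F9 | step 13 | (2R,3S)-5-[3-(tert-butyldimethylsilyloxy)propyl]-3-[(tert-butyldiphenylsilyloxy)methyl]-7-methoxy-2-[3-methoxy-4-(triisopropylsilyloxy)phenyl]-2,3-dihydro-1-benzofuran | CC(C)(C)[Si](C)(C)OCCCc1cc(OC)c2c(c1)[C@@H](CO[Si](c3ccccc3)(c3ccccc3)C(C)(C)C)[C@H](c3ccc(O[Si](C(C)C)(C(C)C)C(C)C)c(OC)c3)O2
F10 | step 13 | 3-{(2R,3S)-3-[(tert-butyldiphenylsilyloxy)methyl]-7-methoxy-2-[3-methoxy-4-(triisopropylsilyloxy)phenyl]-2,3-dihydro-1-benzofuran-5-yl}propan-1-ol | OCCCc1cc(OC)c2c(c1)[C@@H](CO[Si](c3ccccc3)(c3ccccc3)C(C)(C)C)[C@H](c3ccc(O[Si](C(C)C)(C(C)C)C(C)C)c(OC)c3)O2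
F11 | step 13 | (E)-3-[3-methoxy-4-(triisopropylsilyloxy)phenyl]prop-2-enoic acid | OC(=O)/C=C/c1ccc(O[Si](C(C)C)(C(C)C)C(C)C)c(OC)c1
F0 | step 9 | none | none
A1 | alternative 1 | 5-(3-benzyloxypropyl)-1-iodo-3-methoxy-2-{[(1R)-1-[3-methoxy-4-(triisopropylsilyloxy)phenyl]prop-2-en-1-yl]oxy}benzene | C=C[C@H](c1ccc(O[Si](C(C)C)(C(C)C)C(C)C)c(OC)c1)Oc1c(I)cc(CCCOCc2ccccc2)cc1OC
A2 | alternative 1 | (2R,3S)-5-(3-benzyloxypropyl)-7-methoxy-2-[3-methoxy-4-(triisopropylsilyloxy)phenyl]-3-[(2,2,6,6-tetramethylpiperidin-1-yl)oxymethyl]-2,3-dihydro-1-benzofuran | O(Cc1ccccc1)CCCc1cc(OC)c2c(c1)[C@@H](CON1C(C)(C)CCCC1(C)C)[C@H](c1ccc(O[Si](C(C)C)(C(C)C)C(C)C)c(OC)c1)O2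
A3 | alternative 2 | methyl 2-(5-bromo-3-methoxy-2-{[3-methoxy-4-(triisopropylsilyloxy)phenyl]methoxy}phenyl)-2-diazoacetate | COC(=O)C(=[N+]=[N-])c1cc(Br)cc(OC)c1OCc1ccc(O[Si](C(C)C)(C(C)C)C(C)C)c(OC)c1
A4 | alternative 2 | methyl (2R,3R)-5-bromo-7-methoxy-2-[3-methoxy-4-(triisopropylsilyloxy)phenyl]-2,3-dihydro-1-benzofuran-3-carboxylate (trans) | Brc1cc(OC)c2c(c1)[C@@H](C(=O)OC)[C@H](c1ccc(O[Si](C(C)C)(C(C)C)C(C)C)c(OC)c1)O2
A5 | alternative 3 | 4-bromo-2-[(2S)-1-(tert-butyldimethylsilyloxy)-3-(4-hydroxy-3-methoxyphenyl)propan-2-yl]-6-methoxyphenol | COc1cc(Br)cc([C@@H](CO[Si](C)(C)C(C)(C)C)Cc2ccc(O)c(OC)c2)c1O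
A6 | alternative 3 | 4-{(2R,3S)-5-bromo-3-[(tert-butyldimethylsilyloxy)methyl]-7-methoxy-2,3-dihydro-1-benzofuran-2-yl}-2-methoxyphenol | Brc1cc(OC)c2c(c1)[C@@H](CO[Si](C)(C)C(C)(C)C)[C@H](c1ccc(O)c(OC)c1)O2
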